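## The problem

The target, 21, is a 4-aryl-3,4-dihydrocoumarin (chroman-2-one) whose benzo ring A is a phloroglucinol nucleus substituted at every position except C6. C4a carries the C4 stereocentre, C5 and C7 carry free hydroxyls, C8 carries the 3-phenylpropanoyl group and C8a carries the lactone oxygen O1. The only stereocentre is C4 (S), a diarylmethine with no neighbour to relay from, so a chiral catalyst has to set it. Once set it is threatened mainly by strong acid, because the electron-rich ring A would assist ionisation at C4. The hard part is regiochemical: C6 and C8 of a 5,7-dioxygenated dihydrocoumarin are electronically almost alike, so acylation of the finished bicycle cannot be relied on to distinguish them. The same ambiguity returns through the lactone. C5–OH and C8a–O1 both lie ortho to C4a, so with C5–OH free the propanoate arm can move from one oxygen to the other and turn the 8-acyl compound into its 6-acyl isomer. The aryl ester lactone opens with nucleophiles, ring A is easily oxidised or halogenated once its phenols are free, and the aryl ketone is enolisable and reducible; the phenols therefore stay masked until a final neutral step. The plan rests on one feature: C8 and C8a are neighbours bearing an acyl carbon and an oxygen, with the C7 oxygen on the far side of C8. This ortho-acylphenol pair is the formal product of inserting a C8–C8a aryne into the C–O bond of 3-phenylpropanoic acid, and the C7 alkoxy group is placed to send oxygen to C8a and the acyl group to C8.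

## Retrosynthesis

**21 from 20.** The three O–benzyl bonds are cut last. Benzyl ethers survive hydride, n-BuLi, fluoride at high temperature and mild oxidation, and all three fall in one neutral hydrogenolysis in an aprotic solvent. Methyl ethers would need a boron halide and silyl ethers would not survive the fluoride step. The forward reaction must leave the aryl ketone alone and must not give the lactone a chance to migrate to the newly freed C5–OH.

**20 from 17, and 17 from 16.** The O1–C2 bond is cut and C2 is taken back to the alcohol level. In 17 the only free phenol is C8a–OH, so oxidative closure of the primary alcohol onto it can give only the required lactone. The alcohol level is chosen because its triisopropylsilyl ether, 16, is the one chain terminus that is inert both to organolithium chemistry and to the aryne. An ester or amide carbonyl in that position would invite attack by n-BuLi earlier or capture of the aryne through oxygen.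

**16 from 13 and 14.** Two bonds are cut together, C8–C(acyl) and C8a–O. Friedel–Crafts acylation or a Fries shift on a 5,7-dialkoxy arene would leave C6 competing with C8. An aryne fixes both positions, because the two new bonds are made to its two carbons and nowhere else. Precursor 13 is simpler by the whole acyl chain, and 3-phenylpropanoic acid 14 is used as bought. The forward reaction must add the carboxylate oxygen to C8a rather than C8, and the resulting C8 anion must shift the acyl group before it is protonated.

**13 from 10, and 10 from 9.** The C8–Si and O–S bonds are cut. The 2-(trimethylsilyl)aryl triflate comes from ortho-bromophenol 10 by O-silylation, bromine–lithium exchange with retro-Brook shift, and triflation. The bromine comes from phenol-directed bromination of 9, whose only free ortho position is C8. The phenol oxygen of 9 thus directs the halogen, carries silicon to C8 and then leaves as triflate. The C8a oxygen of the target is therefore the carboxyl oxygen of 14, and this exchange of one oxygen for another is the price of the plan.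

**9 from 8, and 8 from 7.** The silyl ether is cut, then the lactone of 7 is restored from the phenol and primary alcohol of 8. Reduction of the lactone is the shortest way to free the C8a phenol while putting the chain at a level that can be protected robustly.

**7 from 5 and 6.** The C4–aryl bond is cut. Rhodium-catalysed asymmetric conjugate addition of arylboronic acid 6 to coumarin 5 makes this bond and the stereocentre together from a flat, achiral acceptor. Acid-mediated hydroarylation of a cinnamic acid would give the racemate. Asymmetric reduction of a 4-arylcoumarin would ask a catalyst to tell two aryl groups apart. The forward step has to overcome the peri C5 benzyloxy group and the electron-rich enoate.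

**5 from 4, and 4 from 1 and 2.** The benzyl ethers are cut, then the C3–C4 double bond and the lactone C–O bond. Wittig olefination of 2,4,6-trihydroxybenzaldehyde 1 with ylide 2 followed by thermal lactonisation gives 5,7-dihydroxycoumarin 4. The symmetry of 1 removes any question of which ortho hydroxyl closes.

## Roads not taken

**Alternative 1:** The cut is O1–C8a alone. The acid A1, a resorcinol-level arene with C8a still bearing hydrogen, would be oxidised with PhI(OAc)2 at its C7 phenol. The carboxyl group would be captured at C4a and, under BF3·OEt2, the acyloxy oxygen would shift to C8a with rearomatisation to lactone A2. Its merits are real. The C8a oxygen is introduced at a C–H position, no silyl triflate has to be built, the lactone closes in the same operation, and A2 is one hydrogenolysis from 21 against three steps after the key step here. The weak points lie in two selectivities with no handle. Oxidation must engage the C7 phenol and not the C5 phenol, and the shift must go to C8a rather than move the C4 carbon. Both happen on an unprotected, electron-rich ring carrying an enolisable ketone. A2 also emerges with C5–OH free in the presence of a Lewis acid, the very situation in which the lactone can wander to C5. The chosen plan is longer but keeps C5 benzylated until the end and takes its regiochemistry from an existing substituent.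

**Alternative 2:** The cut is C4a–C8a and C5–C6, so ring A is built around the stereocentre. Heating siloxyalkyne A3 with cyclobutenone A4 would give phenol A5 by Danheiser benzannulation, with C8a–OH free, C5 silylated and C7 ethylated. This road is better than the chosen one in regiochemical certainty. Every oxygen is differentiated by construction, and neither a bromination nor an aryne addition has to be selective. Against it stand the fragments. A3 needs an enantiopure propargylic stereocentre beside an ester and a silyl ynol ether, and A4 needs its own multistep synthesis. The C7 ethyl ether of A5 can be removed only by reagents that also threaten the lactone and ketone. The C8 side chain arrives as a protected carbinol that must still be deprotected and oxidised. The chosen plan sets against this a shorter linear sequence from a commercial aromatic aldehyde and a single protecting group removed in one neutral step.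

**Alternative 3:** The cut is C2–C3 and C2–O1. Diarylethene A6 would be treated with Pd(OAc)2, a chiral bisphosphine, TsOH and CO. Hydride would go to C4 and palladium to C3, CO would insert, and the phenol would capture the acyl to give A7, which is identical with 20. If it worked it would be the most economical road, since the stereocentre and ring B form in one catalytic step directly before the final deprotection. The doubts are structural. The enantiodetermining hydropalladation is reversible. The C4a aryl group is flanked on both sides and twisted out of conjugation. The capturing phenol is hydrogen-bonded to the C8 ketone. The acid co-catalyst can protonate the electron-rich alkene to a diaryl cation that bypasses the metal. A6 also already contains the C8 acyl group on a pentasubstituted ring, so the regiochemical problem is moved upstream, not solved. The chosen plan is longer, but its stereocentre comes from a reaction of predictable sense and its acyl group from a step that solves the regiochemistry.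

Key step: step 8

Remark on the chemistry: the sense of induction in step 3 is assumed to follow that of unsubstituted coumarin, where the R ligand leads to the R lactone; the CIP priorities at C4 are unchanged here. If the first batch shows the opposite sense, the ligand antipode is used and nothing else changes.

## Route

Step 1
Reactants: 1 2,4,6-trihydroxybenzaldehyde; 2 ethyl (triphenylphosphoranylidene)acetate
Product: 4 5,7-dihydroxycoumarin, via ethyl (E)-3-(2,4,6-trihydroxyphenyl)acrylate 3 (not isolated)
Conditions: PhNEt2, reflux (about 215 °C), N2
Reagents that add atoms: none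
Why: Wittig olefination of the salicylaldehyde, then thermal E-to-Z isomerisation and lactonisation with loss of ethanol, the standard one-flask coumarin synthesis; the two ortho hydroxyls of 1 are equivalent, so only one coumarin can form.

Step 2
Reactants: 4 5,7-dihydroxycoumarin
Product: 5 5,7-bis(benzyloxy)coumarin
Conditions: BnBr (2.3 equiv), K2CO3, DMF, 50 °C
Reagents that add atoms: benzyl bromide, BrCc1ccccc1
Why: Williamson O-alkylation of both phenols; benzyl is chosen because it must survive hydride, n-BuLi, hot fluoride and oxidation and still leave under neutral conditions at the end.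

Step 3
Reactants: 5 5,7-bis(benzyloxy)coumarin; 6 4-(benzyloxy)phenylboronic acid
Product: 7 (S)-5,7-bis(benzyloxy)-4-[4-(benzyloxy)phenyl]chroman-2-one
Conditions: Rh(acac)(C2H4)2 (3 mol %), (S)-SEGPHOS (3.3 mol %), 6 (5 equiv, in portions), 1,4-dioxane/H2O 10:1, 60 °C
Reagents that add atoms: none
Why: Hayashi–Miyaura asymmetric conjugate addition: the aryl–rhodium species formed by transmetalation inserts the C3–C4 double bond and water releases the lactone; the chiral bisphosphine selects the face of C4, and the S ligand is expected to give 4S by analogy with coumarin itself.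

Step 4
Reactants: 7 (S)-5,7-bis(benzyloxy)-4-[4-(benzyloxy)phenyl]chroman-2-one
Product: 8 (S)-3,5-bis(benzyloxy)-2-{1-[4-(benzyloxy)phenyl]-3-hydroxypropyl}phenol
Conditions: LiAlH4, THF, 0 °C to rt; aqueous potassium sodium tartrate work-up
Reagents that add atoms: none
Why: Hydride reduction of the aryl ester frees the C8a phenol and gives the primary alcohol; the benzyl ethers and the C4 centre, which is not alpha to the carbonyl, are untouched.

Step 5
Reactants: 8 (S)-3,5-bis(benzyloxy)-2-{1-[4-(benzyloxy)phenyl]-3-hydroxypropyl}phenol
Product: 9 (S)-3,5-bis(benzyloxy)-2-{1-[4-(benzyloxy)phenyl]-3-(triisopropylsilyloxy)propyl}phenol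
Conditions: TIPSCl (1.1 equiv), imidazole, CH2Cl2, 0 °C
Reagents that add atoms: chlorotriisopropylsilane, CC(C)[Si](Cl)(C(C)C)C(C)C
Why: Silylation under imidazole takes the unhindered primary alcohol far faster than the neutral phenol, which sits beside the branched C4 carbon; the triisopropylsilyl ether is the silyl group most resistant to n-BuLi and to fluoride.

Step 6
Reactants: 9 (S)-3,5-bis(benzyloxy)-2-{1-[4-(benzyloxy)phenyl]-3-(triisopropylsilyloxy)propyl}phenol
Product: 10 (S)-3,5-bis(benzyloxy)-6-bromo-2-{1-[4-(benzyloxy)phenyl]-3-(triisopropylsilyloxy)propyl}phenol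
Conditions: NBS (1.0 equiv), i-Pr2NH (10 mol %), CH2Cl2, −78 to −40 °C, dark
Reagents that add atoms: N-bromosuccinimide, O=C1CCC(=O)N1Br
Why: Amine-catalysed ortho-bromination of a phenol: the N-bromoamine, hydrogen-bonded to the hydroxyl, delivers bromine to the only free ortho carbon, C8, while C6 is para to the hydroxyl and flanked by two benzyloxy groups.

Step 7
Reactants: 10 (S)-3,5-bis(benzyloxy)-6-bromo-2-{1-[4-(benzyloxy)phenyl]-3-(triisopropylsilyloxy)propyl}phenol
Product: 13 (S)-3,5-bis(benzyloxy)-2-{1-[4-(benzyloxy)phenyl]-3-(triisopropylsilyloxy)propyl}-6-(trimethylsilyl)phenyl trifluoromethanesulfonate, via aryl trimethylsilyl ether 11 (not isolated), via lithium 2-silylphenoxide 12 (not isolated)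
Conditions: HMDS, THF, 65 °C, then evaporation; n-BuLi (1.1 equiv), THF, −100 to −80 °C; Tf2O (1.2 equiv), −100 to −78 °C
Reagents that add atoms: hexamethyldisilazane, C[Si](C)(C)N[Si](C)(C)C; trifluoromethanesulfonic anhydride, O=S(=O)(OS(=O)(=O)C(F)(F)F)C(F)(F)F
Why: The standard entry to 2-(trimethylsilyl)aryl triflates: O-silylation, bromine–lithium exchange at C8, retro-Brook 1,3-shift of silicon from oxygen to carbon, and triflation of the resulting phenoxide; the exchange is much faster at this temperature than attack on the benzyl or silyl ethers.

Step 8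
Reactants: 13 (S)-3,5-bis(benzyloxy)-2-{1-[4-(benzyloxy)phenyl]-3-(triisopropylsilyloxy)propyl}-6-(trimethylsilyl)phenyl trifluoromethanesulfonate; 14 3-phenylpropanoic acid
Product: 16 (S)-1-[4,6-bis(benzyloxy)-3-{1-[4-(benzyloxy)phenyl]-3-(triisopropylsilyloxy)propyl}-2-hydroxyphenyl]-3-phenylpropan-1-one, via C8–C8a aryne 15 (not isolated)
Conditions: 14 (1.5 equiv), CsF (5 equiv), THF, 125 °C, sealed tube
Reagents that add atoms: none
Why: Fluoride attacks the C8 trimethylsilyl group and the aryl anion expels the C8a triflate to give aryne 15. The caesium carboxylate formed from 14 and CsF adds through oxygen to C8a, the aryne carbon remote from the C7 benzyloxy group, so the negative charge develops at C8 where the inductive pull of the C7 oxygen stabilises it. The C8 anion then attacks the adjacent ester carbonyl through a four-membered alkoxide that collapses to the ortho-acyl phenoxide, an anionic Fries-type 1,3-shift of the acyl group from oxygen to carbon. The closest known reaction type is the insertion of arynes from 2-(trimethylsilyl)aryl triflates into the C–O bond of carboxylic acids with CsF in hot THF, which gives ortho-hydroxyaryl ketones, and 3-alkoxyarynes are known to take nucleophiles at the remote carbon. No ring is closed and no stereocentre is made; C4 is not acidic under these conditions and the hindered silyl ether oxygen does not compete for the aryne. The step needs regioselectivity (oxygen to C8a) and chemoselectivity (acyl shift before protonation of the C8 anion); the first should come from the C7 alkoxy group outweighing the steric bias of the C4a side chain, the second from the high temperature, the aprotic solvent and only a small excess of acid.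

Step 9
Reactants: 16 (S)-1-[4,6-bis(benzyloxy)-3-{1-[4-(benzyloxy)phenyl]-3-(triisopropylsilyloxy)propyl}-2-hydroxyphenyl]-3-phenylpropan-1-one
Product: 17 (S)-1-[4,6-bis(benzyloxy)-3-{1-[4-(benzyloxy)phenyl]-3-hydroxypropyl}-2-hydroxyphenyl]-3-phenylpropan-1-one
Conditions: Bu4NF, AcOH (1:1, 1.5 equiv), THF, rt
Reagents that add atoms: none
Why: Fluoride cleavage of the silyl ether; buffering with acetic acid keeps the medium near neutral so that the hydrogen-bonded phenol and the enolisable ketone are not disturbed.

Step 10
Reactants: 17 (S)-1-[4,6-bis(benzyloxy)-3-{1-[4-(benzyloxy)phenyl]-3-hydroxypropyl}-2-hydroxyphenyl]-3-phenylpropan-1-one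
Product: 20 (S)-5,7-bis(benzyloxy)-4-[4-(benzyloxy)phenyl]-8-(3-phenylpropanoyl)chroman-2-one, via hydroxy aldehyde 18 (not isolated), via lactol 19 (not isolated)
Conditions: TEMPO (0.2 equiv), PhI(OAc)2 (2.5 equiv), CH2Cl2, rt
Reagents that add atoms: none
Why: Nitroxyl-catalysed oxidative lactonisation as used for 1,5-diols: the primary alcohol gives the aldehyde, the C8a phenol closes on it (6-exo-trig) to the lactol, and the lactol is oxidised to the lactone; C8a–OH is the only free phenol, so ring B can close only at O1, and its hydrogen bond to the C8 ketone should protect ring A from the oxidant.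

Step 11
Reactants: 20 (S)-5,7-bis(benzyloxy)-4-[4-(benzyloxy)phenyl]-8-(3-phenylpropanoyl)chroman-2-one
Product: 21 (S)-5,7-dihydroxy-4-(4-hydroxyphenyl)-8-(3-phenylpropanoyl)chroman-2-one
Conditions: H2 (1 atm), 10% Pd/C, EtOAc, rt
Reagents that add atoms: none
Why: Hydrogenolysis of the three benzyl ethers; the chelated ortho-hydroxyaryl ketone resists reduction, and a neutral aprotic solvent gives the lactone no catalyst or alcohol with which to open or migrate to the freed C5–OH.

## Compound list

1 | 2,4,6-trihydroxybenzaldehyde | O=Cc1c(O)cc(O)cc1O | starting material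
2 | ethyl (triphenylphosphoranylidene)acetate | CCOC(=O)C=P(c1ccccc1)(c1ccccc1)c1ccccc1 | starting material
3 | ethyl (E)-3-(2,4,6-trihydroxyphenyl)acrylate | CCOC(=O)/C=C/c1c(O)cc(O)cc1O | intermediate
4 | 5,7-dihydroxycoumarin | O=C1C=Cc2c(O)cc(O)cc2O1 | intermediate
5 | 5,7-bis(benzyloxy)coumarin | O=C1C=Cc2c(OCc3ccccc3)cc(OCc3ccccc3)cc2O1 | intermediate
6 | 4-(benzyloxy)phenylboronic acid | OB(O)c1ccc(OCc2ccccc2)cc1 | starting material
7 | (S)-5,7-bis(benzyloxy)-4-[4-(benzyloxy)phenyl]chroman-2-one | O=C1C[C@@H](c2ccc(OCc3ccccc3)cc2)c2c(OCc3ccccc3)cc(OCc3ccccc3)cc2O1 | intermediate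
8 | (S)-3,5-bis(benzyloxy)-2-{1-[4-(benzyloxy)phenyl]-3-hydroxypropyl}phenol | OCC[C@@H](c1ccc(OCc2ccccc2)cc1)c1c(OCc2ccccc2)cc(OCc2ccccc2)cc1O | intermediate
9 | (S)-3,5-bis(benzyloxy)-2-{1-[4-(benzyloxy)phenyl]-3-(triisopropylsilyloxy)propyl}phenol | CC(C)[Si](C(C)C)(C(C)C)OCC[C@@H](c1ccc(OCc2ccccc2)cc1)c1c(OCc2ccccc2)cc(OCc2ccccc2)cc1O | intermediate
10 | (S)-3,5-bis(benzyloxy)-6-bromo-2-{1-[4-(benzyloxy)phenyl]-3-(triisopropylsilyloxy)propyl}phenol | CC(C)[Si](C(C)C)(C(C)C)OCC[C@@H](c1ccc(OCc2ccccc2)cc1)c1c(OCc2ccccc2)cc(OCc2ccccc2)c(Br)c1O | intermediate
11 | (S)-{3,5-bis(benzyloxy)-6-bromo-2-[1-(4-(benzyloxy)phenyl)-3-(triisopropylsilyloxy)propyl]phenoxy}trimethylsilane | CC(C)[Si](C(C)C)(C(C)C)OCC[C@@H](c1ccc(OCc2ccccc2)cc1)c1c(OCc2ccccc2)cc(OCc2ccccc2)c(Br)c1O[Si](C)(C)C | intermediate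
12 | lithium (S)-3,5-bis(benzyloxy)-2-{1-[4-(benzyloxy)phenyl]-3-(triisopropylsilyloxy)propyl}-6-(trimethylsilyl)phenoxide | CC(C)[Si](C(C)C)(C(C)C)OCC[C@@H](c1ccc(OCc2ccccc2)cc1)c1c(OCc2ccccc2)cc(OCc2ccccc2)c([Si](C)(C)C)c1[O-].[Li+] | intermediate
13 | (S)-3,5-bis(benzyloxy)-2-{1-[4-(benzyloxy)phenyl]-3-(triisopropylsilyloxy)propyl}-6-(trimethylsilyl)phenyl trifluoromethanesulfonate | CC(C)[Si](C(C)C)(C(C)C)OCC[C@@H](c1ccc(OCc2ccccc2)cc1)c1c(OCc2ccccc2)cc(OCc2ccccc2)c([Si](C)(C)C)c1OS(=O)(=O)C(F)(F)F | intermediate
14 | 3-phenylpropanoic acid | OC(=O)CCc1ccccc1 | starting material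
15 | (S)-3,5-bis(benzyloxy)-6-{1-[4-(benzyloxy)phenyl]-3-(triisopropylsilyloxy)propyl}-1,2-didehydrobenzene (the C8–C8a aryne) | CC(C)[Si](C(C)C)(C(C)C)OCC[C@@H](c1ccc(OCc2ccccc2)cc1)C1=C(OCc2ccccc2)C=C(OCc2ccccc2)C#C1 | intermediate
16 | (S)-1-[4,6-bis(benzyloxy)-3-{1-[4-(benzyloxy)phenyl]-3-(triisopropylsilyloxy)propyl}-2-hydroxyphenyl]-3-phenylpropan-1-one | CC(C)[Si](C(C)C)(C(C)C)OCC[C@@H](c1ccc(OCc2ccccc2)cc1)c1c(OCc2ccccc2)cc(OCc2ccccc2)c(C(=O)CCc2ccccc2)c1O | intermediate
17 | (S)-1-[4,6-bis(benzyloxy)-3-{1-[4-(benzyloxy)phenyl]-3-hydroxypropyl}-2-hydroxyphenyl]-3-phenylpropan-1-one | OCC[C@@H](c1ccc(OCc2ccccc2)cc1)c1c(OCc2ccccc2)cc(OCc2ccccc2)c(C(=O)CCc2ccccc2)c1O | intermediate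
18 | (S)-3-[4,6-bis(benzyloxy)-2-hydroxy-3-(3-phenylpropanoyl)phenyl]-3-[4-(benzyloxy)phenyl]propanal | O=CC[C@@H](c1ccc(OCc2ccccc2)cc1)c1c(OCc2ccccc2)cc(OCc2ccccc2)c(C(=O)CCc2ccccc2)c1O | intermediate
19 | (4S)-5,7-bis(benzyloxy)-4-[4-(benzyloxy)phenyl]-2-hydroxy-8-(3-phenylpropanoyl)chromane (both C2 epimers) | OC1C[C@@H](c2ccc(OCc3ccccc3)cc2)c2c(OCc3ccccc3)cc(OCc3ccccc3)c(C(=O)CCc3ccccc3)c2O1 | intermediate
20 | (S)-5,7-bis(benzyloxy)-4-[4-(benzyloxy)phenyl]-8-(3-phenylpropanoyl)chroman-2-one | O=C1C[C@@H](c2ccc(OCc3ccccc3)cc2)c2c(OCc3ccccc3)cc(OCc3ccccc3)c(C(=O)CCc3ccccc3)c2O1 | intermediate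
21 | (S)-5,7-dihydroxy-4-(4-hydroxyphenyl)-8-(3-phenylpropanoyl)chroman-2-one | O=C1C[C@@H](c2ccc(O)cc2)c2c(O)cc(O)c(C(=O)CCc3ccccc3)c2O1 | target

## Step count and risks

Total step count: 11. Longest linear sequence: 11 steps, from 1 to 21.

**Step 8 (key step).** Three things may go wrong.
- The C8 anion may be protonated by the acid or by bifluoride before the acyl shift, which ends in simple O-arylation.
- The branched C4a side chain may push part of the carboxylate to C8 and erode the regioselectivity.
- The silyl ether may be lost before the aryne is consumed, after which the chain alkoxide would capture the aryne.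

The fallback sets out from 10 and avoids the aryne. The phenol is protected with NaH and chloromethyl methyl ether as the aryl methoxymethyl ether F1. Bromine–lithium exchange with n-BuLi at −78 °C and addition of N-methoxy-N-methyl-3-phenylpropanamide (Weinreb ketone synthesis) give the protected ketone F2. HCl in methanol then removes both the methoxymethyl and the silyl group. The fallback comes back to the route at 17.

**Step 3.** The peri C5 benzyloxy group and the electron-rich enoate may make insertion of the aryl–rhodium species slower than protodeboronation of 6, so that conversion stalls. The fallback makes the C4–C4a bond from the nucleophilic arene side instead. It sets out from no numbered compound: commercial 3,5-bis(benzyloxy)phenol and (E)-3-[4-(benzyloxy)phenyl]prop-2-enal take the place of 1, 2 and 6. Iminium catalysis with (S)-α,α-diphenylprolinol trimethylsilyl ether should bring about Friedel–Crafts alkylation ortho to the hydroxyl and hemiacetal closure to the lactol F3. On the usual shielding model this catalyst should give 4S, to be confirmed by correlation. NaBH4 then reduces F3, and the fallback comes back to the route at 8.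

**Step 6.** Bromination may also take place at C6, or twice, because both free ring positions are strongly activated; this would be poor regioselectivity, not lack of reactivity. The fallback sets out from 9 and replaces electrophilic substitution by directed metalation. Isopropyl isocyanate and Et3N give the aryl isopropylcarbamate F4. In-situ N-silylation, ortho-lithiation with n-BuLi and TMEDA at −78 °C and quenching with Me3SiCl give the C8-silylated carbamate F5; C8 is the only free ortho position and is further acidified by the C7 oxygen. Et2NH and DBU in MeCN release the silylphenol F6, the conjugate acid of 12, and PhNTf2 triflates it in the same flask. The fallback comes back to the route at 13.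

**Step 10.** The trivalent iodine oxidant may attack the free, electron-rich phenol in competition with the alcohol. Closure to the lactol may also be slow because C8a–OH is tied up in its hydrogen bond to the ketone. The fallback sets out from 17 and separates the two oxidations. Swern oxidation, which does not touch the doubly ortho-substituted phenol, gives the lactol 19, which is isolated; at that stage the phenol oxygen is part of the ring. Ag2CO3 on Celite in hot toluene then dehydrogenates the lactol. The fallback comes back to the route at 20, and no compound outside the list is made (F0).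

**Step 11.** The aryl ketone may be over-reduced on long exposure, or the lactone may migrate to C5–OH once that phenol is free. The fallback sets out from 20 and removes the benzyl groups without hydrogen, using BCl3 and pentamethylbenzene in CH2Cl2 at −78 °C with a cold quench. It comes back to the route at 21, and no compound outside the list is made (F0).

## Further compounds

F1 | step 8 | (S)-{3-[4,6-bis(benzyloxy)-3-bromo-2-(methoxymethoxy)phenyl]-3-[4-(benzyloxy)phenyl]propoxy}triisopropylsilane | CC(C)[Si](C(C)C)(C(C)C)OCC[C@@H](c1ccc(OCc2ccccc2)cc1)c1c(OCc2ccccc2)cc(OCc2ccccc2)c(Br)c1OCOC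
F2 | step 8 | (S)-1-[4,6-bis(benzyloxy)-3-{1-[4-(benzyloxy)phenyl]-3-(triisopropylsilyloxy)propyl}-2-(methoxymethoxy)phenyl]-3-phenylpropan-1-one | CC(C)[Si](C(C)C)(C(C)C)OCC[C@@H](c1ccc(OCc2ccccc2)cc1)c1c(OCc2ccccc2)cc(OCc2ccccc2)c(C(=O)CCc2ccccc2)c1OCOC
F3 | step 3 | (4S)-5,7-bis(benzyloxy)-4-[4-(benzyloxy)phenyl]chroman-2-ol (both C2 epimers) | OC1C[C@@H](c2ccc(OCc3ccccc3)cc2)c2c(OCc3ccccc3)cc(OCc3ccccc3)cc2O1
F4 | step 6 | (S)-3,5-bis(benzyloxy)-2-{1-[4-(benzyloxy)phenyl]-3-(triisopropylsilyloxy)propyl}phenyl isopropylcarbamate | CC(C)[Si](C(C)C)(C(C)C)OCC[C@@H](c1ccc(OCc2ccccc2)cc1)c1c(OCc2ccccc2)cc(OCc2ccccc2)cc1OC(=O)NC(C)C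
F5 | step 6 | (S)-3,5-bis(benzyloxy)-2-{1-[4-(benzyloxy)phenyl]-3-(triisopropylsilyloxy)propyl}-6-(trimethylsilyl)phenyl isopropylcarbamate | CC(C)[Si](C(C)C)(C(C)C)OCC[C@@H](c1ccc(OCc2ccccc2)cc1)c1c(OCc2ccccc2)cc(OCc2ccccc2)c([Si](C)(C)C)c1OC(=O)NC(C)C
F6 | step 6 | (S)-3,5-bis(benzyloxy)-2-{1-[4-(benzyloxy)phenyl]-3-(triisopropylsilyloxy)propyl}-6-(trimethylsilyl)phenol | CC(C)[Si](C(C)C)(C(C)C)OCC[C@@H](c1ccc(OCc2ccccc2)cc1)c1c(OCc2ccccc2)cc(OCc2ccccc2)c([Si](C)(C)C)c1O
F0 | step 10 | none | none
F0 | step 11 | none | none
A1 | alternative 1 | (S)-3-[4-(benzyloxy)phenyl]-3-[2,4-dihydroxy-5-(3-phenylpropanoyl)phenyl]propanoic acid | OC(=O)C[C@@H](c1ccc(OCc2ccccc2)cc1)c1cc(C(=O)CCc2ccccc2)c(O)cc1O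
A2 | alternative 1 | (S)-4-[4-(benzyloxy)phenyl]-5,7-dihydroxy-8-(3-phenylpropanoyl)chroman-2-one | O=C1C[C@@H](c2ccc(OCc3ccccc3)cc2)c2c(O)cc(O)c(C(=O)CCc3ccccc3)c2O1
A3 | alternative 2 | methyl (S)-3-[4-(benzyloxy)phenyl]-5-(triisopropylsilyloxy)pent-4-ynoate | COC(=O)C[C@@H](c1ccc(OCc2ccccc2)cc1)C#CO[Si](C(C)C)(C(C)C)C(C)C
A4 | alternative 2 | 2-[1-(tert-butyldimethylsilyloxy)-3-phenylpropyl]-3-ethoxycyclobut-2-en-1-one | CCOC1=C(C(CCc2ccccc2)O[Si](C)(C)C(C)(C)C)C(=O)C1
A5 | alternative 2 | methyl (S)-3-[4-(benzyloxy)phenyl]-3-{3-[1-(tert-butyldimethylsilyloxy)-3-phenylpropyl]-4-ethoxy-2-hydroxy-6-(triisopropylsilyloxy)phenyl}propanoate | COC(=O)C[C@@H](c1ccc(OCc2ccccc2)cc1)c1c(O[Si](C(C)C)(C(C)C)C(C)C)cc(OCC)c(C(O[Si](C)(C)C(C)(C)C)CCc2ccccc2)c1O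
A6 | alternative 3 | 1-[4,6-bis(benzyloxy)-3-{1-[4-(benzyloxy)phenyl]ethenyl}-2-hydroxyphenyl]-3-phenylpropan-1-one | C=C(c1ccc(OCc2ccccc2)cc1)c1c(OCc2ccccc2)cc(OCc2ccccc2)c(C(=O)CCc2ccccc2)c1O
A7 | alternative 3 | (S)-5,7-bis(benzyloxy)-4-[4-(benzyloxy)phenyl]-8-(3-phenylpropanoyl)chroman-2-one | O=C1C[C@@H](c2ccc(OCc3ccccc3)cc2)c2c(OCc3ccccc3)cc(OCc3ccccc3)c(C(=O)CCc3ccccc3)c2O1
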